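Ring A of the octalin (C1, C2, C3, C4, C4a, C8a) carries a carbonyl on quaternary C1, the C1–C2 bond and a C3=C4 alkene: the imprint of an ester enolate Claisen shift. Ring B is therefore made first, with the axial C6 methyl and both fusion centres (C4a, C8a) set, and a trans-fused δ-lactone is closed between C1 and a trienyl carbinol at C4. Its silyl ketene acetal rearranges through the only possible boat, forming C1–C2, cleaving C4–O and contracting the lactone to ring A, with C1, C2 and the C1 carboxyl delivered in one operation. The carboxyl is then grown into the threonine-derived pyrrolidine-2,4-dione.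

Key step: step 13

Remarks on the chemistry:
- Locants C1 to C8a are those of the target decalin (C1 quaternary) for every intermediate; CIP descriptors in names are for orientation and the SMILES strings decide.
- The 3-acyl tetramic acid is written in the enol form given; its tautomers interconvert.
- (S)-(−)-Pulegone and (+)-MIB, (2R)-3-exo-morpholinoisoborneol, are assumed purchasable.

Step 1
Reactants: 1 (S)-(−)-pulegone
Product: 2 pulegone oxide (both spiro epimers)
Conditions: 30% aq. H2O2, NaOH (cat.), MeOH, 0 °C → rt
Reagents that add atoms: hydrogen peroxide OO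
Why: Weitz–Scheffer nucleophilic epoxidation of the enone; the methyl-bearing centre is remote and the spiro configuration is lost again in step 2.

Step 2
Reactants: 2 pulegone oxide
Product: 3 (5S)-5-methyl-2-(phenylsulfanyl)cyclohexan-1-one (both C2 epimers)
Conditions: NaSPh, THF, reflux; then H2O
Reagents that add atoms: sodium benzenethiolate [Na+].[S-]c1ccccc1
Why: Thiolate opening of the α,β-epoxy ketone at the ring α-carbon and retro-aldol loss of acetone from the resulting β-alkoxide put sulfur on the carbonyl side away from the methyl group, which fixes where the alkene will form.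

Step 3
Reactants: 3 (5S)-5-methyl-2-(phenylsulfanyl)cyclohexan-1-one
Product: 5 (S)-5-methylcyclohex-2-en-1-one, via sulfoxide 4 (not isolated)
Conditions: mCPBA (1.0 equiv), CH2Cl2, −78 °C; aq. NaHCO3 wash; then CaCO3, toluene, 90 °C
Reagents that add atoms: none
Why: Sulfide oxidation and thermal syn-elimination of benzenesulfenic acid (sulfoxide pyrolysis) can only use the C3 hydrogens, so the enone should form regiospecifically with the stereocentre untouched.

Step 4
Reactants: 5 (S)-5-methylcyclohex-2-en-1-one, 6 methyl bromoacetate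
Product: 8 keto ester methyl 2-[(1R,2R,4S)-2-ethenyl-4-methyl-6-oxocyclohexyl]acetate, via bromomagnesium enolate 7 (not isolated)
Conditions: CH2=CHMgBr (1.3 equiv), CuBr·SMe2 (10 mol %), THF, −78 → −40 °C; then DMPU, 6, −78 → −20 °C; cold aq. NH4Cl
Reagents that add atoms: vinylmagnesium bromide C=C[Mg]Br
Why: Copper-catalysed 1,4-addition of the vinyl Grignard reagent occurs axially at C4a anti to the C6 methyl (trans-3,5) and the regiodefined enolate is alkylated at C8a anti to the adjacent vinyl group (trans-2,3), a conjugate addition–enolate alkylation sequence that sets C4a and C8a relative to C6 and leaves the methyl axial on the future ring B.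

Step 5
Reactants: 8 keto ester
Product: 9 tosylhydrazone of 8
Conditions: TsNHNH2, EtOH, rt, no added acid
Reagents that add atoms: 4-methylbenzenesulfonohydrazide Cc1ccc(cc1)S(=O)(=O)NN
Why: Hydrazone condensation at the only ketone under near-neutral conditions, chosen so that C8a, the one epimerisable centre next to the C=N bond, is not equilibrated.

Step 6
Reactants: 9 tosylhydrazone
Product: 11 vinyl ester methyl 2-[(1R,2R,4R)-2-ethenyl-4-methylcyclohexyl]acetate, via N-boryl hydrazine 10 (not isolated)
Conditions: catecholborane, CHCl3, 0 °C → rt; then NaOAc·3H2O, reflux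
Reagents that add atoms: none
Why: Catecholborane adds hydride to carbon and boron to nitrogen, and acetate-triggered loss of sulfinate and N2 from the diazene replaces the C8 carbonyl by CH2, a Wolff–Kishner-type deoxygenation mild enough for the ester, the vinyl group and C8a.

Step 7
Reactants: 11 vinyl ester
Product: 13 aldehyde ester methyl 2-[(1R,2S,4R)-2-formyl-4-methylcyclohexyl]acetate, via ozonide 12 (not isolated)
Conditions: O3, CH2Cl2, −78 °C; then PPh3, −78 °C → rt; quick filtration through Et3N-washed silica, used at once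
Reagents that add atoms: ozone [O-][O+]=O
Why: Ozonolysis with reductive work-up cleaves the only alkene to the C4 formyl group under neutral conditions, so C4a (now α to the aldehyde) should keep its configuration.

Step 8
Reactants: 14 (2E,4E)-hexa-2,4-dienal
Product: 15 (3E,5E)-1,1-dibromohepta-1,3,5-triene
Conditions: CBr4, PPh3, CH2Cl2, 0 °C
Reagents that add atoms: carbon tetrabromide BrC(Br)(Br)Br
Why: First stage of the Corey–Fuchs homologation, a Wittig reaction of the dibromomethylene ylide that leaves the E,E-diene untouched.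

Step 9
Reactants: 15 (3E,5E)-1,1-dibromohepta-1,3,5-triene
Product: 17 (3E,5E)-hepta-3,5-dien-1-yne, via lithium acetylide 16 (not isolated)
Conditions: n-BuLi (2.1 equiv), Et2O, −78 → 0 °C; then H2O; ether exchanged for toluene by careful distillation, kept as a titrated solution
Reagents that add atoms: none
Why: Second stage of the Corey–Fuchs alkyne synthesis: bromine–lithium exchange, Fritsch–Buttenberg–Wiechell 1,2-shift and deprotonation give the acetylide, which water protonates.

Step 10
Reactants: 17 (3E,5E)-hepta-3,5-dien-1-yne, 13 aldehyde ester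
Product: 21 trienyl hydroxy ester, via alkenylborane 18 (not isolated), via alkenylzinc 19 (not isolated), via zinc alkoxide 20 (not isolated)
Conditions: Cy2BH (from BH3·SMe2 and cyclohexene), toluene, 0 °C → rt; Me2Zn, −78 °C; (+)-MIB (5 mol %), then 13, −78 → −10 °C; pH 7 aqueous quench
Reagents that add atoms: none
Why: Syn-hydroboration of the terminal alkyne, boron-to-zinc exchange and amino alcohol-catalysed 1,2-addition of the (E)-alkenylzinc form the C3–C4 bond; the ligand enantiomer is the one that sends the alkenyl group to the Re face of the formyl group (expected for (+)-MIB, as (−)-MIB is Si-selective), which sets the R carbinol against what should be a modest opposing Felkin–Anh bias.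

Step 11
Reactants: 21 trienyl hydroxy ester
Product: 22 trans-fused trienyl δ-lactone
Conditions: DBU (0.3 equiv), 4 Å MS, toluene, 50 °C; chromatography on Et3N-washed silica (removes any C4 epimer)
Reagents that add atoms: none
Why: Base-catalysed intramolecular transesterification (lactonisation) is possible only from the diequatorial conformer and locks the trans-fused chair with trienyl equatorial and methyl axial; acid is avoided because the trienyl carbinol ester ionises easily.

Step 12
Reactants: 22 trienyl δ-lactone
Product: 24 α-methyl lactone, via lithium enolate 23 (not isolated)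
Conditions: LiN(iPr)2 (1.05 equiv), THF, −78 °C; then MeI, −78 → −40 °C
Reagents that add atoms: iodomethane CI
Why: Lactone enolate alkylation; the new C1 centre need not be controlled (the equatorial-methyl epimer is written) because C1 becomes planar again in step 13.

Step 13
Reactants: 24 α-methyl lactone
Product: 27 octalin carboxylic acid, via silyl ketene acetal 25 (not isolated), via silyl ester 26 (not isolated)
Conditions: KN(SiMe3)2, Me3SiCl, THF–toluene, −78 °C → rt; then toluene, 90–105 °C; then aq. citric acid, THF, rt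
Reagents that add atoms: none
Why: O-Silylation of the lactone enolate gives a cyclic ketene acetal whose C1=C(OSi)–O–C4–C3=C2 array undergoes a concerted [3,3] shift (Ireland–Claisen rearrangement) that forms C1–C2, breaks C4–O and moves the alkene to C3=C4; the closest known reaction type is the Claisen ring contraction of 6-alkenyl tetrahydropyran-2-one silyl ketene acetals to cyclohex-3-enecarboxylic acids. Ring A (C1, C2, C3, C4, C4a, C8a) closes by this ring contraction of the six-membered lactone, and because C1 and C4 stay tied through C8a–C4a the transition state can only be a boat, here twisted by the trans fusion to ring B, which makes the new ring alkene cis. C1 is controlled by the C4 carbinol: the alkenyl arm, cis to H4a, reaches C1 on the face anti to H8a, so the carboxyl ends cis to H8a and the methyl trans to it. C2 is controlled by the E geometry of the proximal alkene within the boat, which places the pentadienyl group cis to the carboxyl. The step needs complete suprafacial 1,3-chirality transfer and reaction of the proximal alkene alone; the single accessible boat, the ring-fixed ketene acetal geometry (both α-methyl epimers converge) and the fact that only the first triene double bond is allylic to oxygen should secure this. The C6 methyl takes no part, and the twist of the boat is expected to cost heating but not selectivity.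

Step 14
Reactants: 27 octalin carboxylic acid, 28 S-tert-butyl thioacetate
Product: 31 β-keto thioester, via acid chloride 29 (not isolated), via lithium thioester enolate 30 (not isolated)
Conditions: 1-chloro-N,N,2-trimethylprop-1-en-1-amine, CH2Cl2, 0 °C → rt, concentrate; 28 (2.5 equiv), LiN(SiMe3)2 (2.5 equiv), THF, −78 °C, then 29, −78 → −20 °C; aq. NH4Cl
Reagents that add atoms: none
Why: Neutral acid chloride formation and crossed Claisen C-acylation of the thioester enolate; the acid chloride has no α-hydrogen, so no ketene can form, and the second equivalent of enolate takes up the acidic product.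

Step 15
Reactants: 32 L-threonine methyl ester hydrochloride
Product: 33 methyl (2S,3R)-2-amino-3-[(tert-butyldimethylsilyl)oxy]butanoate
Conditions: t-BuMe2SiCl, imidazole, DMF, rt; aq. NaHCO3
Reagents that add atoms: tert-butyl(chloro)dimethylsilane CC(C)(C)[Si](C)(C)Cl
Why: O-Silylation of the secondary alcohol (any N-silyl amine is hydrolysed on work-up); neither stereocentre is involved.

Step 16
Reactants: 31 β-keto thioester, 33 O-silyl threonine methyl ester
Product: 34 β-keto amide
Conditions: AgOCOCF3, Et3N, THF, 0 °C → rt, dark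
Reagents that add atoms: none
Why: Silver-promoted thioester aminolysis, in which thiophilic activation lets the amine acylate under conditions too mild to epimerise the amino ester.

Step 17
Reactants: 34 β-keto amide
Product: 35 O-silyl tetramic acid
Conditions: NaOMe (2.5 equiv), MeOH, 0 °C → rt, 15–30 min; cold dilute HCl to pH 3
Reagents that add atoms: none
Why: Lacey–Dieckmann cyclisation of the β-keto amide carbanion onto the methyl ester closes the pyrrolidine-2,4-dione; short contact with base should limit epimerisation at C5 of the heterocycle and β-elimination of the silyloxy group.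

Step 18
Reactants: 35 O-silyl tetramic acid
Product: 36 target CNP0298257.2
Conditions: 48% aq. HF, MeCN, 0 °C → rt
Reagents that add atoms: none
Why: Fluoride-driven cleavage of the silyl ether under acidic conditions, in which the 3-acyl tetramic acid should not epimerise and the diene and ring alkene are inert.

Compound list
1 | (S)-(−)-pulegone, (5S)-5-methyl-2-(propan-2-ylidene)cyclohexan-1-one | C[C@H]1CCC(=C(C)C)C(=O)C1 | starting material
2 | pulegone oxide, (6S)-2,2,6-trimethyl-1-oxaspiro[2.5]octan-4-one, both spiro epimers | C[C@H]1CCC2(OC2(C)C)C(=O)C1 | intermediate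
3 | (5S)-5-methyl-2-(phenylsulfanyl)cyclohexan-1-one, both C2 epimers | C[C@H]1CCC(Sc2ccccc2)C(=O)C1 | intermediate
4 | (5S)-5-methyl-2-(phenylsulfinyl)cyclohexan-1-one, isomer mixture | C[C@H]1CCC(S(=O)c2ccccc2)C(=O)C1 | intermediate
5 | (S)-5-methylcyclohex-2-en-1-one | C[C@H]1CC=CC(=O)C1 | intermediate
6 | methyl bromoacetate | COC(=O)CBr | starting material
7 | bromomagnesium (3R,5S)-3-ethenyl-5-methylcyclohex-1-en-1-olate | C=C[C@H]1C[C@H](C)CC(O[Mg]Br)=C1 | intermediate
8 | methyl 2-[(1R,2R,4S)-2-ethenyl-4-methyl-6-oxocyclohexyl]acetate (vinyl and acetate arm trans, vinyl and methyl trans) | C=C[C@H]1C[C@H](C)CC(=O)[C@@H]1CC(=O)OC | intermediate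
9 | tosylhydrazone of 8 at the ring ketone | C=C[C@H]1C[C@H](C)CC(=NNS(=O)(=O)c2ccc(C)cc2)[C@@H]1CC(=O)OC | intermediate
10 | adduct of catecholborane across the C=N bond of 9 (H on carbon, 1,3,2-benzodioxaborol-2-yl on nitrogen; new CH centre undefined) | C=C[C@H]1C[C@H](C)CC(N(B2Oc3ccccc3O2)NS(=O)(=O)c2ccc(C)cc2)[C@@H]1CC(=O)OC | intermediate
11 | methyl 2-[(1R,2R,4R)-2-ethenyl-4-methylcyclohexyl]acetate | C=C[C@H]1C[C@H](C)CC[C@@H]1CC(=O)OC | intermediate
12 | ozonide of 11, methyl 2-[(1R,2S,4R)-4-methyl-2-(1,2,4-trioxolan-3-yl)cyclohexyl]acetate (trioxolane centre undefined) | C1(OCOO1)[C@H]2C[C@H](C)CC[C@@H]2CC(=O)OC | intermediate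
13 | methyl 2-[(1R,2S,4R)-2-formyl-4-methylcyclohexyl]acetate | O=C[C@H]1C[C@H](C)CC[C@@H]1CC(=O)OC | intermediate
14 | (2E,4E)-hexa-2,4-dienal (sorbaldehyde) | C/C=C/C=C/C=O | starting material
15 | (3E,5E)-1,1-dibromohepta-1,3,5-triene | C/C=C/C=C/C=C(Br)Br | intermediate
16 | lithium (3E,5E)-hepta-3,5-dien-1-yn-1-ide | C/C=C/C=C/C#C[Li] | intermediate
17 | (3E,5E)-hepta-3,5-dien-1-yne | C/C=C/C=C/C#C | intermediate
18 | dicyclohexyl[(1E,3E,5E)-hepta-1,3,5-trien-1-yl]borane | C/C=C/C=C/C=C/B(C1CCCCC1)C1CCCCC1 | intermediate
19 | [(1E,3E,5E)-hepta-1,3,5-trien-1-yl](methyl)zinc | C/C=C/C=C/C=C/[Zn]C | intermediate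
20 | methylzinc alkoxide of 21 | C/C=C/C=C/C=C/[C@@H](O[Zn]C)[C@H]1C[C@H](C)CC[C@@H]1CC(=O)OC | intermediate
21 | methyl 2-[(1R,2S,4R)-2-[(1R,2E,4E,6E)-1-hydroxyocta-2,4,6-trien-1-yl]-4-methylcyclohexyl]acetate | C/C=C/C=C/C=C/[C@@H](O)[C@H]1C[C@H](C)CC[C@@H]1CC(=O)OC | intermediate
22 | (1R,4aR,7R,8aS)-1-[(1E,3E,5E)-hepta-1,3,5-trien-1-yl]-7-methyl-1,4,4a,5,6,7,8,8a-octahydro-3H-isochromen-3-one (trans-fused, trienyl equatorial and cis to H4a, methyl axial) | C/C=C/C=C/C=C/[C@@H]1[C@H]2C[C@H](C)CC[C@@H]2CC(=O)O1 | intermediate
23 | lithium enolate of 22 | C/C=C/C=C/C=C/[C@@H]1[C@H]2C[C@H](C)CC[C@@H]2C=C(O[Li])O1 | intermediate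
24 | (1R,4R,4aS,7R,8aS)-1-[(1E,3E,5E)-hepta-1,3,5-trien-1-yl]-4,7-dimethyl-1,4,4a,5,6,7,8,8a-octahydro-3H-isochromen-3-one (α-methyl lactone, equatorial-methyl epimer written, either epimer serves) | C/C=C/C=C/C=C/[C@@H]1[C@H]2C[C@H](C)CC[C@@H]2[C@@H](C)C(=O)O1 | intermediate
25 | trimethylsilyl ketene acetal of 24 (endocyclic C1=C double bond, OSiMe3 on the former carbonyl carbon) | C/C=C/C=C/C=C/[C@@H]1[C@H]2C[C@H](C)CC[C@@H]2C(C)=C(O[Si](C)(C)C)O1 | intermediate
26 | trimethylsilyl ester of 27 | C/C=C/C=C/[C@H]1C=C[C@H]2C[C@H](C)CC[C@@H]2[C@@]1(C)C(=O)O[Si](C)(C)C | intermediate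
27 | (1R,2S,4aR,6R,8aS)-1,6-dimethyl-2-[(1E,3E)-penta-1,3-dien-1-yl]-1,2,4a,5,6,7,8,8a-octahydronaphthalene-1-carboxylic acid | C/C=C/C=C/[C@H]1C=C[C@H]2C[C@H](C)CC[C@@H]2[C@@]1(C)C(=O)O | intermediate
28 | S-tert-butyl ethanethioate (S-tert-butyl thioacetate) | CC(=O)SC(C)(C)C | starting material
29 | acid chloride of 27 | C/C=C/C=C/[C@H]1C=C[C@H]2C[C@H](C)CC[C@@H]2[C@@]1(C)C(=O)Cl | intermediate
30 | lithium enolate of 28 | C=C(O[Li])SC(C)(C)C | intermediate
31 | S-tert-butyl 3-[(1R,2S,4aR,6R,8aS)-1,6-dimethyl-2-[(1E,3E)-penta-1,3-dien-1-yl]-1,2,4a,5,6,7,8,8a-octahydronaphthalen-1-yl]-3-oxopropanethioate | C/C=C/C=C/[C@H]1C=C[C@H]2C[C@H](C)CC[C@@H]2[C@@]1(C)C(=O)CC(=O)SC(C)(C)C | intermediate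
32 | L-threonine methyl ester hydrochloride | COC(=O)[C@@H](N)[C@@H](C)O.Cl | starting material
33 | methyl (2S,3R)-2-amino-3-[(tert-butyldimethylsilyl)oxy]butanoate | COC(=O)[C@@H](N)[C@@H](C)O[Si](C)(C)C(C)(C)C | intermediate
34 | β-keto amide, N-acyl derivative of 33 with the 3-oxopropanoyl unit of 31 | C/C=C/C=C/[C@H]1C=C[C@H]2C[C@H](C)CC[C@@H]2[C@@]1(C)C(=O)CC(=O)N[C@H](C(=O)OC)[C@@H](C)O[Si](C)(C)C(C)(C)C | intermediate
35 | (5S)-5-[(1R)-1-[(tert-butyldimethylsilyl)oxy]ethyl] analogue of the target (silyl ether of 36) | C/C=C/C=C/[C@H]1C=C[C@H]2C[C@H](C)CC[C@@H]2[C@@]1(C)C(=O)C1=C(O)[C@H]([C@@H](C)O[Si](C)(C)C(C)(C)C)NC1=O | intermediate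
36 | CNP0298257.2, (5S)-3-{[(1R,2S,4aR,6R,8aS)-1,6-dimethyl-2-[(1E,3E)-penta-1,3-dien-1-yl]-1,2,4a,5,6,7,8,8a-octahydronaphthalen-1-yl]carbonyl}-4-hydroxy-5-[(1R)-1-hydroxyethyl]-1,5-dihydro-2H-pyrrol-2-one | C/C=C/C=C/[C@H]1C=C[C@H]2C[C@H](C)CC[C@@H]2[C@@]1(C)C(=O)C1=C(O)[C@H]([C@@H](C)O)NC1=O | target

Total step count: 18 steps.
Longest linear sequence: 15 steps from (S)-(−)-pulegone (steps 1–7, 10–14, 16–18).

Steps most likely to fail

1. Step 13. The trans ring fusion resists the boat that the sigmatropic shift needs, so the ketene acetal may outlast heating or decay before it rearranges, by desilylation back to 24 or by ionisation of the trienyl C4–O bond. The fallback assembles ring A from open-chain pieces; it sets out from 11 and rejoins the route at 27. Compound 11 is α-methylated (LiN(iPr)2, MeI, THF, −78 °C) to the α-methyl ester F1 and saponified (LiOH, aq. THF) to the acid F2. Separately, 14 is extended by Horner–Wadsworth–Emmons olefination with triethyl phosphonoacetate to ethyl (2E,4E,6E)-octa-2,4,6-trienoate F3 and reduced with iBu2AlH to (2E,4E,6E)-octa-2,4,6-trien-1-ol F4. Esterification of F2 with F4 (DCC, DMAP) should give the trienyl ester F5. An open-chain Ireland–Claisen rearrangement (KN(SiMe3)2, Me3SiCl, THF, −78 °C → 60 °C) through the silyl ketene acetal F6 and the silyl ester F7 should give, after hydrolysis, the diene acid F8, with quaternary C1 and with a vinyl and the pentadienyl group on C2. Ring-closing metathesis of the two vinyl groups with the first-generation Grubbs catalyst RuCl2(=CHPh)(PCy3)2 would close C3=C4 and return 27. Stereocontrol at C1 and C2 rests here on ketene acetal geometry and A(1,3) strain from C8a and is weaker, so the isomer matching 27 would have to be separated.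

2. Step 10. Reagent control may not override the opposing substrate bias, or the uncatalysed background addition may compete, giving poor facial selectivity at the C4 carbinol. The fallback sets C4 by hydride delivery to a ketone; it sets out from 13 and 17 and rejoins at 21. The addition is run as in step 10 but with achiral 2-(dimethylamino)ethanol as promoter, giving 21 together with its carbinol epimer F9. The mixture is oxidised (Dess–Martin periodinane, NaHCO3, CH2Cl2, 0 °C) to the trienyl ketone F10. A 1,2-selective reduction (NaBH4, CeCl3·7H2O, MeOH, −78 °C) should then favour 21, because Felkin–Anh hydride addition to F10 leads to the same carbinol that is anti-Felkin for alkenyl addition to 13. The minor epimer from step 10 can be recycled the same way.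

3. Step 14. Acylation at the shielded, neopentyl carbonyl may be slow, so the enolate is consumed by thioester self-condensation and the acid chloride reverts to 27 on work-up. The fallback attaches the two carbons at the aldehyde oxidation level; it sets out from 27 and rejoins at 31. Reduction with LiAlH4 (Et2O, 0 °C) should give the primary alcohol F11, and Dess–Martin oxidation the aldehyde F12, which has no α-hydrogen. Aldol addition of the lithium enolate 30 (THF, −78 °C) would give the β-hydroxy thioester F13 as carbinol epimers, and a second Dess–Martin oxidation returns 31.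

Further compounds
F1 | step 13 | methyl 2-(2-ethenyl-4-methylcyclohexyl)propanoate, ring configuration of 11, both α-epimers | C=C[C@H]1C[C@H](C)CC[C@@H]1C(C)C(=O)OC
F2 | step 13 | 2-(2-ethenyl-4-methylcyclohexyl)propanoic acid, ring configuration of 11, both α-epimers | C=C[C@H]1C[C@H](C)CC[C@@H]1C(C)C(=O)O
F3 | step 13 | ethyl (2E,4E,6E)-octa-2,4,6-trienoate | C/C=C/C=C/C=C/C(=O)OCC
F4 | step 13 | (2E,4E,6E)-octa-2,4,6-trien-1-ol | C/C=C/C=C/C=C/CO
F5 | step 13 | (2E,4E,6E)-octa-2,4,6-trien-1-yl ester of F2 | C=C[C@H]1C[C@H](C)CC[C@@H]1C(C)C(=O)OC/C=C/C=C/C=C/C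
F6 | step 13 | trimethylsilyl ketene acetal of F5 | C=C[C@H]1C[C@H](C)CC[C@@H]1C(C)=C(O[Si](C)(C)C)OC/C=C/C=C/C=C/C
F7 | step 13 | trimethylsilyl ester of F8 | C=C[C@H]1C[C@H](C)CC[C@@H]1[C@@](C)(C(=O)O[Si](C)(C)C)[C@H](C=C)/C=C/C=C/C
F8 | step 13 | (4E,6E)-3-ethenyl-2-methyl-2-(2-ethenyl-4-methylcyclohexyl)octa-4,6-dienoic acid, isomer with the C1 and C2 configuration of 27 | C=C[C@H]1C[C@H](C)CC[C@@H]1[C@@](C)(C(=O)O)[C@H](C=C)/C=C/C=C/C
F9 | step 10 | carbinol (1S) epimer of 21 | C/C=C/C=C/C=C/[C@H](O)[C@H]1C[C@H](C)CC[C@@H]1CC(=O)OC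
F10 | step 10 | methyl 2-[4-methyl-2-[(2E,4E,6E)-octa-2,4,6-trienoyl]cyclohexyl]acetate, ring configuration of 13 | C/C=C/C=C/C=C/C(=O)[C@H]1C[C@H](C)CC[C@@H]1CC(=O)OC
F11 | step 14 | primary alcohol from reduction of 27 (CH2OH on C1) | C/C=C/C=C/[C@H]1C=C[C@H]2C[C@H](C)CC[C@@H]2[C@@]1(C)CO
F12 | step 14 | aldehyde corresponding to 27 (CHO on C1) | C/C=C/C=C/[C@H]1C=C[C@H]2C[C@H](C)CC[C@@H]2[C@@]1(C)C=O
F13 | step 14 | S-tert-butyl 3-hydroxy-3-(octalin-1-yl)propanethioate, carbinol epimers | C/C=C/C=C/[C@H]1C=C[C@H]2C[C@H](C)CC[C@@H]2[C@@]1(C)C(O)CC(=O)SC(C)(C)C
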